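**Assumption:** the SMILES is taken as definitive. It encodes a cis-fused eastern decalin, (4aR,8S,8aS), and a (3S,5aS,6S,7S,9aS)-decahydro-1-benzoxepine. The ent-Shi ketone (L-fructose-derived) and trans,trans-farnesyl chloride are treated as purchasable. Nothing here has been run; selectivities are predictions.

## Retrosynthetic overview

1. Cut the bond between the enone β-carbon (C4) and the CH2CH2 linker: western primary alkyl-cerium plus eastern cis-fused enone 17, then Babler–Dauben 1,3-oxidative transposition. The C8 tertiary OH is added last by Mukaiyama hydration.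
2. Western half: oxepane, cyclohexane and a temporary γ-lactone are formed in one epoxonium cascade of a diepoxy tert-butyl homofarnesate (the proposed new step). Epoxides come from ent-Shi epoxidation; the lactone supplies the two linker carbons.
3. Eastern half: ring 1 is (S)-carvone (sets C8a). Quaternary C5 comes from Sakurai allylation with kinetic cis protonation (sets C4a), ring 2 from RCM, and the enone is restored by Saegusa oxidation.
4. Ring order: west, oxepane then cyclohexane (one step); east, chiral-pool cyclohexanone then cyclohexene; the fragments are joined after all four rings exist.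

Locants: compounds 15–18 use 1-naphthalenone numbering; 19–21 use the target's 2(1H)-naphthalenone numbering. "W" = (3S,5aS,6S,7S,9aS)-2,2,5a,7-tetramethyl-3,7-bis(triethylsilyloxy)decahydro-1-benzoxepin-6-yl.

## Western fragment

**Step 1**
Reactants: 1, (2E,6E)-farnesyl chloride
Product: 2, (3E,7E)-4,8,12-trimethyltrideca-3,7,11-trienoic acid (homofarnesic acid)
Conditions: Rieke Ba (BaI2, Li biphenylide), THF, −78 °C; CO2; H3O+
Reagents that add atoms: carbon dioxide, O=C=O
Why: α-selective, geometry-retentive carboxylation of an allylbarium reagent gives the linear β,γ-unsaturated acid without E/Z scrambling.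

**Step 2**
Reactants: 2, homofarnesic acid
Product: 3, tert-butyl (3E,7E)-4,8,12-trimethyltrideca-3,7,11-trienoate
Conditions: O-tert-butyl-N,N'-diisopropylisourea, CH2Cl2, rt
Reagents that add atoms: O-tert-butyl-N,N'-diisopropylisourea, CC(C)NC(=NC(C)C)OC(C)(C)C
Why: neutral isourea esterification avoids acid (polyene cyclization) and base (β,γ to α,β isomerization).

**Step 3**
Reactants: 3, tert-butyl homofarnesate
Product: 4, tert-butyl (3E,7S,8S,11S)-7,8:11,12-diepoxy-4,8,12-trimethyltridec-3-enoate
Conditions: ent-Shi ketone (0.4 equiv), Oxone (2.4 equiv), K2CO3, Bu4NHSO4, MeCN/DMM/pH 10.5 buffer, 0 °C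
Reagents that add atoms: Oxone (KHSO5), [K+].[O-]S(=O)(=O)OO
Why: Shi asymmetric epoxidation; the L-series dioxirane gives (S,S)/(S) epoxides on the two distal trisubstituted alkenes, while the 3,4-alkene is deactivated inductively by the adjacent CH2CO2tBu.

**Step 4**
Reactants: 4, diepoxy ester
Product: 5, 7-O γ-lactone of [(3S,5aS,6S,7S,9aS)-3,7-dihydroxy-2,2,5a,7-tetramethyldecahydro-1-benzoxepin-6-yl]acetic acid (trans-fused oxepane/cyclohexane, trans-fused lactone, free 3-OH)
Conditions: TMSOTf (1.3 equiv), 2,6-di-tert-butyl-4-methylpyridine, CH2Cl2, −78 °C; then TBAF/AcOH, THF, 0 °C (O–SiMe3 cleavage)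
Reagents that add atoms: none
Why: Proposed new method: silyl activation of the terminal epoxide lets the internal epoxide oxygen attack C12 (7-endo) to form a bridged epoxonium ion; its tertiary C8–O bond is opened anti by the C3=C4 alkene through a chair transition state while the tert-butyl ester carbonyl captures the developing C4 cation (anti addition, then loss of isobutylene), so C7 and C11 are retained from the epoxides, C8 is inverted, and the E-alkene sets the equatorial lactone oxygen and equatorial CH2 at C4/C3; the closest known reaction type is the Lewis-acid tandem endo-oxacyclization/carbacyclization of polyepoxides ended by enol-silane or allylsilane terminators, combined with the lactone termination of homofarnesic acid polyene cyclization and tert-butyl carbonate/ester trapping of cations.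

**Step 5**
Reactants: 5, hydroxy lactone
Product: 6, (3S,5aS,6S,7S,9aS)-6-(2-hydroxyethyl)-2,2,5a,7-tetramethyldecahydro-1-benzoxepine-3,7-diol
Conditions: LiAlH4, THF, 0 °C to rt
Reagents that add atoms: none
Why: hydride reduction of the lactone unmasks the equatorial tertiary alcohol and the two-carbon linker; no stereocentre is touched.

**Step 6**
Reactants: 6, triol
Product: 7, tris(triethylsilyl) ether of 6
Conditions: TESOTf (4.5 equiv), 2,6-lutidine, CH2Cl2, 0 °C to rt
Reagents that add atoms: triethylsilyl triflate, CC[Si](CC)(CC)OS(=O)(=O)C(F)(F)F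
Why: silyl triflate silylates even the tertiary alcohol, which must be capped to prevent tetrahydrofuran formation once the primary position is activated.

**Step 7**
Reactants: 7, tris-TES ether
Product: 8, 2-[(3S,5aS,6S,7S,9aS)-2,2,5a,7-tetramethyl-3,7-bis(triethylsilyloxy)decahydro-1-benzoxepin-6-yl]ethan-1-ol
Conditions: PPTS (cat.), MeOH/CH2Cl2, −10 °C
Reagents that add atoms: none
Why: acid-catalysed solvolysis removes the unhindered primary TES ether much faster than the neopentyl-type secondary and the tertiary ones.

**Step 8**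
Reactants: 8, primary alcohol
Product: 9, (3S,5aS,6S,7S,9aS)-6-(2-iodoethyl)-2,2,5a,7-tetramethyl-3,7-bis(triethylsilyloxy)decahydro-1-benzoxepine
Conditions: I2, PPh3, imidazole, CH2Cl2, 0 °C
Reagents that add atoms: iodine, II
Why: Appel-type (Garegg) iodination of the primary alcohol under near-neutral conditions.

## Eastern fragment

**Step 9**
Reactants: 10, (S)-(+)-carvone
Product: 11, (2RS,5S)-2-methyl-5-(prop-1-en-2-yl)cyclohexan-1-one (dihydrocarvone)
Conditions: L-Selectride, THF, −78 °C; NH4Cl
Reagents that add atoms: none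
Why: conjugate hydride reduction temporarily removes the ring enone so that only the exocyclic enone made later can accept the allyl group; C5 is untouched.

**Step 10**
Reactants: 11, dihydrocarvone
Product: 12, (3S,6RS)-2-(2-hydroxypropan-2-yl)-6-methyl-3-(prop-1-en-2-yl)cyclohexan-1-one (C2 epimers)
Conditions: LDA, THF, −78 °C; ZnCl2; acetone
Reagents that add atoms: acetone, CC(C)=O
Why: kinetic deprotonation at the CH2 α-carbon and a zinc-mediated aldol with acetone; the new stereocentre is destroyed in the next step.

**Step 11**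
Reactants: 12, aldol adduct
Product: 13, (3R,6RS)-6-methyl-3-(prop-1-en-2-yl)-2-(propan-2-ylidene)cyclohexan-1-one (the CIP label changes; the carvone-derived centre is spatially unchanged)
Conditions: SOCl2, pyridine, 0 °C; then DBU, CH2Cl2, rt
Reagents that add atoms: none
Why: dehydration followed by base equilibration converges on the conjugated isopropylidene ketone (pulegone-type).

**Step 12**
Reactants: 13, isopropylidene ketone
Product: 14, (2R,3S,6RS)-6-methyl-2-(2-methylpent-4-en-2-yl)-3-(prop-1-en-2-yl)cyclohexan-1-one (2,3-cis)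
Conditions: allyltrimethylsilane, TiCl4, CH2Cl2, −78 °C; quench MeOH/aq. NH4Cl at −78 °C
Reagents that add atoms: allyltrimethylsilane, C=CC[Si](C)(C)C
Why: Sakurai–Hosomi conjugate allylation builds the quaternary gem-dimethyl carbon, and the titanium enolate (isopropenyl pseudo-axial through A(1,2) strain) is protonated anti to it to give the cis-2,3 isomer; any trans isomer can be recycled by enolization and kinetic reprotonation.

**Step 13**
Reactants: 14, diene ketone
Product: 15, (2RS,4aS,8aR)-2,5,8,8-tetramethyl-3,4,4a,7,8,8a-hexahydronaphthalen-1(2H)-one (cis-fused)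
Conditions: Grubbs II (5 mol %), CH2Cl2 (5 mM), 40 °C
Reagents that add atoms: none
Why: ring-closing metathesis of the allyl and isopropenyl groups (loss of ethylene) closes ring 2 as a trisubstituted cyclohexene without touching the cis stereocentres.

**Step 14**
Reactants: 15, bicyclic ketone
Product: 16, trimethyl{[(4aS,8aR)-2,5,8,8-tetramethyl-3,4,4a,7,8,8a-hexahydronaphthalen-1-yl]oxy}silane
Conditions: LDA, THF, −78 °C; TMSCl, Et3N
Reagents that add atoms: chlorotrimethylsilane, C[Si](C)(C)Cl
Why: LDA removes the accessible C2–H rather than the C8a–H shielded by the gem-dimethyl group, giving the silyl enol ether regioselectively and leaving the ring fusion intact.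

**Step 15**
Reactants: 16, silyl enol ether
Product: 17, (4aS,8aR)-2,5,8,8-tetramethyl-4a,7,8,8a-tetrahydronaphthalen-1(4H)-one (cis-fused)
Conditions: Pd(OAc)2 (1.1 equiv), MeCN, rt
Reagents that add atoms: none
Why: Saegusa–Ito oxidation (β-hydride elimination toward the ring CH2) regenerates the carvone-type enone under neutral conditions.

## Union and completion

**Step 16**
Reactants: 9, western iodide; 17, eastern enone
Product: 18, (1RS,4aS,8aR)-2,5,8,8-tetramethyl-1-(2-W-ethyl)-1,4,4a,7,8,8a-hexahydronaphthalen-1-ol
Conditions: 9, t-BuLi (2.05 equiv), Et2O, −78 °C; anhydrous CeCl3, THF, −78 °C; then 17, −78 to −40 °C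
Reagents that add atoms: none
Why: iodine–lithium exchange and transmetalation to the organocerium give clean 1,2-addition to the hindered, enolizable enone; the new carbinol centre is erased in the next step.

**Step 17**
Reactants: 18, tertiary allylic alcohol
Product: 19, (4aR,8aS)-3,5,5,8-tetramethyl-4-(2-W-ethyl)-4a,5,6,8a-tetrahydronaphthalen-2(1H)-one
Conditions: PCC, 4 Å MS, CH2Cl2, rt
Reagents that add atoms: none
Why: Babler–Dauben oxidation ([3,3] shift of the chromate ester, then oxidation) moves the oxygen to C2 and places the tetrasubstituted C3=C4 alkene; C4a/C8a are not epimerizable under these conditions.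

**Step 18**
Reactants: 19, dienone
Product: 20, (4aR,8S,8aS)-8-hydroxy-3,5,5,8-tetramethyl-4-(2-W-ethyl)-4a,5,6,7,8,8a-hexahydronaphthalen-2(1H)-one
Conditions: Co(acac)2 (0.3 equiv), PhSiH3, O2 (1 atm), THF/i-PrOH, rt; then PPh3
Reagents that add atoms: dioxygen, O=O
Why: Mukaiyama hydration (metal-hydride H-atom transfer) converts only the trisubstituted C7=C8 alkene (the tetrasubstituted enone is inert) to the tertiary radical, which O2 should trap on the convex face, anti to the pseudo-axial C8a–C1 bond, placing OH cis to H-8a.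

**Step 19**
Reactants: 20, bis-TES ether
Product: 21, target
Conditions: HF·pyridine, pyridine/THF, 0 °C to rt
Reagents that add atoms: none
Why: fluoride-mediated global desilylation releases the secondary and tertiary western alcohols without affecting the enone or the tertiary carbinols.

## Compound list

1 | (2E,6E)-farnesyl chloride | CC(C)=CCC/C(C)=C/CC/C(C)=C/CCl | starting material
2 | (3E,7E)-homofarnesic acid | CC(C)=CCC/C(C)=C/CC/C(C)=C/CC(=O)O | intermediate
3 | tert-butyl (3E,7E)-homofarnesate | CC(C)=CCC/C(C)=C/CC/C(C)=C/CC(=O)OC(C)(C)C | intermediate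
4 | tert-butyl (3E,7S,8S,11S)-7,8:11,12-diepoxy-4,8,12-trimethyltridec-3-enoate | CC(C)(C)OC(=O)C/C=C(\C)CC[C@@H]1O[C@@]1(C)CC[C@@H]1OC1(C)C | intermediate
5 | tricyclic hydroxy γ-lactone (3S,5aS,6S,7S,9aS) | O=C1C[C@H]2[C@]3(C)CC[C@H](O)C(C)(C)O[C@H]3CC[C@]2(C)O1 | intermediate
6 | (3S,5aS,6S,7S,9aS)-6-(2-hydroxyethyl)-2,2,5a,7-tetramethyldecahydro-1-benzoxepine-3,7-diol | OCC[C@H]1[C@]2(C)CC[C@H](O)C(C)(C)O[C@H]2CC[C@]1(C)O | intermediate
7 | tris-TES ether of 6 | CC[Si](CC)(CC)OCC[C@H]1[C@]2(C)CC[C@H](O[Si](CC)(CC)CC)C(C)(C)O[C@H]2CC[C@]1(C)O[Si](CC)(CC)CC | intermediate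
8 | 2-W-ethan-1-ol | OCC[C@H]1[C@]2(C)CC[C@H](O[Si](CC)(CC)CC)C(C)(C)O[C@H]2CC[C@]1(C)O[Si](CC)(CC)CC | intermediate
9 | W–CH2CH2–I (2-iodoethyl bis-TES benzoxepane) | ICC[C@H]1[C@]2(C)CC[C@H](O[Si](CC)(CC)CC)C(C)(C)O[C@H]2CC[C@]1(C)O[Si](CC)(CC)CC | intermediate
10 | (S)-(+)-carvone | CC1=CC[C@@H](CC1=O)C(C)=C | starting material
11 | (2RS,5S)-dihydrocarvone | CC1CC[C@@H](CC1=O)C(C)=C | intermediate
12 | (3S,6RS)-2-(2-hydroxypropan-2-yl)-6-methyl-3-(prop-1-en-2-yl)cyclohexan-1-one | CC1CC[C@H](C(C)=C)C(C1=O)C(C)(C)O | intermediate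
13 | (3R,6RS)-6-methyl-3-(prop-1-en-2-yl)-2-(propan-2-ylidene)cyclohexan-1-one | CC1CC[C@H](C(C)=C)C(C1=O)=C(C)C | intermediate
14 | (2R,3S,6RS)-6-methyl-2-(2-methylpent-4-en-2-yl)-3-(prop-1-en-2-yl)cyclohexan-1-one | CC1CC[C@H](C(C)=C)[C@@H](C1=O)C(C)(C)CC=C | intermediate
15 | (2RS,4aS,8aR)-2,5,8,8-tetramethyl-3,4,4a,7,8,8a-hexahydronaphthalen-1(2H)-one | CC1CC[C@H]2[C@@H](C1=O)C(C)(C)CC=C2C | intermediate
16 | TMS enol ether of 15 | CC1=C(O[Si](C)(C)C)[C@@H]2[C@H](CC1)C(C)=CCC2(C)C | intermediate
17 | (4aS,8aR)-2,5,8,8-tetramethyl-4a,7,8,8a-tetrahydronaphthalen-1(4H)-one | CC1=CC[C@H]2[C@@H](C1=O)C(C)(C)CC=C2C | intermediate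
18 | coupled tertiary allylic alcohol (C1 epimers) | CC1=CC[C@H]2[C@@H](C1(O)CC[C@H]1[C@]3(C)CC[C@H](O[Si](CC)(CC)CC)C(C)(C)O[C@H]3CC[C@]1(C)O[Si](CC)(CC)CC)C(C)(C)CC=C2C | intermediate
19 | coupled transposed enone with C7=C8 alkene | CC1=C(CC[C@H]2[C@]3(C)CC[C@H](O[Si](CC)(CC)CC)C(C)(C)O[C@H]3CC[C@]2(C)O[Si](CC)(CC)CC)[C@@H]2[C@H](CC1=O)C(C)=CCC2(C)C | intermediate
20 | bis-TES ether of the target | CC1=C(CC[C@H]2[C@]3(C)CC[C@H](O[Si](CC)(CC)CC)C(C)(C)O[C@H]3CC[C@]2(C)O[Si](CC)(CC)CC)[C@@H]2[C@H](CC1=O)[C@@](C)(O)CCC2(C)C | intermediate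
21 | target | CC1=C(CC[C@H]2[C@]3(C)CC[C@H](O)C(C)(C)O[C@H]3CC[C@]2(C)O)[C@@H]2[C@H](CC1=O)[C@@](C)(O)CCC2(C)C | target

## Summary

Total steps: 19. Longest linear sequence: 12 (Steps 1–8, then 16–19). The eastern branch is 7 steps (9–15) before the union.

Steps most likely to fail, each with a fallback:

1. **Step 4 (proposed lactone-terminated oxa/carbacyclization).** The ester-deactivated alkene may not intercept the epoxonium ion, giving monocyclic oxepanes or elimination products. Fallback (known chemistry): use an established terminator. Prepare the analogous (S,S,S)-diepoxide bearing a 2-(trimethylsilylmethyl)alkene (allylsilane) terminator and a protected 2-hydroxyethyl chain, and run the known TMSOTf cascade to the benzoxepane with an exocyclic methylene. Then mCPBA from the equatorial face and LiAlH4 install the equatorial tertiary alcohol, converging on 8.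

2. **Step 16 (organocerium addition to the hindered, enolizable ketone of 17).** Fallback: form the same bond by Pd cross-coupling. Convert 15 to its enol triflate (LDA, PhNTf2; same regiochemistry as 16) and run a B-alkyl Suzuki–Miyaura coupling with the alkyl-9-BBN from 9 (t-BuLi, then B-OMe-9-BBN) to give the C3=C4 tetrasubstituted alkene directly. Allylic oxidation at C2 (CrO3·3,5-dimethylpyrazole) then gives 19; the regioselectivity of that oxidation is its own weak point.

3. **Step 18 (late Mukaiyama hydration; facial and chemoselectivity).** Fallback: install the C8 oxygen on the eastern fragment before coupling. Epoxidize 17 with mCPBA (convex face), open with LiAlH4 (trans-diaxial at C7; the ketone is also reduced), reoxidize the allylic alcohol with MnO2, and protect as the TES ether. Carry this through Steps 16, 17 and 19.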